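(All runs were generated by integration for substances that don't exist; the scatter is artificial.)

I kept the books in moles per litre of starting material and closed them once the readings had stopped moving.

| flask | starting material | reagent | protic impurity | remark | time |
|---|---|---|---|---|---|
| south-west | 0.14 M | 2 equiv | 0.010 M | run made earlier |  |
| west | 0.22 M | 2 equiv | 0.010 M | run made earlier |  |
| south-east | 0.10 M | 2 equiv | 0.0050 M | run made earlier |  |
| flask | 0.10 M | 2.00 equiv | 0.0100 M |  | 5.0 d |

| run | time / d | target / % | isomer of the product / % |
|---|---|---|---|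
| south-west | 0.417 | 27.6 | 46.4 |
| south-west | 0.625 | 26.6 | 47.4 |
| south-west | 0.833 | 26.6 | 47.4 |
| south-west | 1.25 | 26.9 | 47.0 |
| south-west | 2.00 | 26.8 | 46.9 |
| south-west | 3.00 | 27.0 | 46.3 |
| south-west | 5.00 | 27.1 | 47.1 |
| west | 0.250 | 31.0 | 50.0 |
| west | 0.833 | 29.5 | 51.7 |
| west | 1.25 | 29.7 | 52.1 |
| west | 2.00 | 29.6 | 52.1 |
| west | 3.00 | 29.6 | 51.8 |
| west | 4.00 | 29.3 | 51.2 |
| west | 5.00 | 29.8 | 52.3 |
| south-east | 0.417 | 25.6 | 44.5 |
| south-east | 0.833 | 25.3 | 44.8 |
| south-east | 1.25 | 25.3 | 44.7 |
| south-east | 2.50 | 25.4 | 44.8 |
| south-east | 5.00 | 25.9 | 45.0 |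

(scatter of a reading: 0.3 percentage points)

- ratio of target to isomer of the product at 2.0 min
- ratio of target to isomer of the product at 5.0 d
- which of target and isomer of the product there is more of at 5.0 d

- the numbers in the tables scatter with a standard deviation of 0.3 percentage points

In the south-west run at 2.00 d, target and isomer of the product together held 0.103 M of the 0.14 M charged. I supposed that each mole of protic impurity removed one mole of starting material as quenched substrate, which left 0.0268 M of it free beside 0.177 M of reagent. Dividing the bound amount by the product of those two gave 21.8 M⁻¹, and the same books gave 22.8 M⁻¹ for the west run and 21.8 M⁻¹ for the south-east run. I carried their mean, 22.1 M⁻¹, as the binding number: c(target) plus c(isomer of the product), over c(starting material) times c(reagent), once the flask is at rest.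

Against an even split, a ratio of 1, the same readings put target over isomer of the product at 0.569, which is thermodynamic control if the ratio holds. For the flask, 0.0672 M came out bound, so I entered 24.3 % target and 42.8 % isomer of the product.

The forecast gave 0.8 at 2.0 min and 0.57 at 5.0 d, with isomer of the product ahead, reasoning that “this looks like an equilibrium”.

The flask gave 2.00 at 2.0 min and 0.571 at 5.0 d, with 24.4 % target against 42.7 % isomer of the product. At the start, the forward step to the isomer of the product used starting material at 0.49 of the rate of the forward step to target. From the flask's own amounts at 5.0 d, the binding number reads 22.0 M⁻¹.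

    starting material + reagent ⇌ isomer of the product (K = 14.0 M⁻¹, k = 3.70 M⁻¹ h⁻¹)
    starting material + protic impurity → quenched substrate (k = 380 M⁻¹ h⁻¹)
    starting material + reagent ⇌ target (K = 8.00 M⁻¹, k = 7.50 M⁻¹ h⁻¹)

With 8.00 equiv of reagent, 22.1 M⁻¹ put 5.35 % of the starting material free in that neighbour flask. The computed neighbour flask ended with 5.38 % free and 53.9 % isomer of the product.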